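All runs were computed on assumed constants; the scatter is artificial.

The ratio of isomer of the product B to target reads 0.631 in the alder run and 0.655 in the cedar run at 3.00 min, although cedar carries more catalyst. So we treat target and isomer B as one pool in pre-equilibrium. We carry one quantity: the pool share, the part of that pool which is isomer B, 39.1% as read from both runs at that time. Isomer B is then this share times the fraction left in the pool. We reckon what is left, not what is made.

| flask | substrate | catalyst | remark | time |
|---|---|---|---|---|
| alder | 0.40 M | 0.56 mM | run made earlier |  |
| cedar | 0.40 M | 0.88 mM | run made earlier |  |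
| flask | 0.40 M | 0.40 mM |  | 1.0 h |

- alder (time / min: isomer of the product B / %, target / %, substrate / %): 0.667: 25.0, 67.3, 6.5; 3.00: 35.0, 55.5, 3.7; 12.0: 31.3, 49.1, 2.7; 60.0: 29.1, 43.9, 1.7
- cedar (time / min: isomer of the product B / %, target / %, substrate / %): 0.667: 27.2, 65.6, 3.7; 3.00: 34.4, 52.5, 3.7; 12.0: 29.6, 47.0, 2.3; 60.0: 29.2, 43.1, 2.3

(readings scatter by 0.5 percentage points)

- percent here means substrate units held: one self-condensation product counts as two
- the analysis behind the earlier runs scatters by 0.5 percentage points, standard deviation
- reactions considered so far: target + catalyst <-> isomer of the product A + catalyst; substrate + catalyst <-> target + catalyst; catalyst <-> dormant form; 2 substrate -> self-condensation product; target <-> isomer of the product B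

* when, up to 1.0 h, the flask holds most isomer of the product B, in min
* the amount of isomer of the product B, in percent of the substrate charged, at that time

First, the catalyst. The step from target to isomer of the product A (isomer A below) runs on catalyst, so by hand less catalyst should leave more in the pool. The readings at 3.00 min lean that way. Substrate reads 3.7% in both runs, and the part missing from the balance is 5.80% in alder and more, 9.40%, in cedar. Scaled in proportion to catalyst, down to the 0.40 mM of the flask, we reckon a missing part of 4.22%. Taking the same substrate reading for the flask, we reckon 92.1% left in its pool, and we expect 36.0% of isomer B near 3.00 min.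

Next, the time. In alder, isomer B reads 35.0% at 3.00 min and 31.3% at 12.0 min. So the highest alder reading comes early, and by hand a limit well short of 1.0 h should leave the peak of the flask standing.

The forecast gives 35.6% (from 34.4% to 37%) at 2.4 min (from 1.7 min to 3.5 min), by “Setting the transient's rise equal to the slow drain”. Its height stands below our reckoning.

The flask reaches 36.1% at 2.65 min.

    target + catalyst ⇌ isomer of the product A + catalyst, rate k1*[catalyst]*[target] forward; the back reaction follows from the equilibrium constant (K = 0.560, k = 3.30 M⁻¹ s⁻¹)
    substrate + catalyst ⇌ target + catalyst, rate k2*[substrate]*[catalyst] forward; the back reaction follows from the equilibrium constant (K = 19.0, k = 330 M⁻¹ s⁻¹)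
    catalyst ⇌ dormant form (K = 1.60, k = 0.140 s⁻¹)
    2 substrate → self-condensation product (k = 6.80 × 10⁻⁵ M⁻¹ s⁻¹)
    target ⇌ isomer of the product B (K = 0.640, k = 0.0150 s⁻¹)

Target and isomer B relax with a half-life of 0.301 min, far shorter than the 22.8 min forward half-life of target going to isomer A at 1.00 h. At the peak the flask holds 3.02% substrate and 4.45% isomer A, and the pool share times what is left gives 36.2%. The neighbour flask, with the same charge but read at 25 min, also reached 36.1%. At its end, with 2.46% substrate and 20.8% isomer A, the share gives 30.0%, and that flask holds 30.0%.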